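Ring B is opened between C9 and C10 (eudesmane numbering). C4 of ring A, the carbon that ends up bearing the C3=C4 alkene and the C15 ester arm, is carried as a ketone: conjugated through C5=C10 it turns the methyl-bearing C10 into a radical acceptor. The key step is a 6-endo radical conjugate addition of a primary C9 radical onto C10 of a 2-alkyl-3-methylcyclohex-2-enone; it closes ring B, creates the quaternary C10 under control of C7 and leaves the C4 ketone, which then fixes C5 by equilibration and becomes the C3=C4–C15 unit via an enol triflate. The precursor is a bromoalkyl enone whose C7 carries a malonate, the masked acrylate.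

Key step: step 6

Remark: eudesmane numbering is used (C10 quaternary ring-fusion carbon, C5 ring-fusion CH, C4 the alkene carbon bearing C15, C7 the acrylate-bearing carbon, C9 the ring-B CH2 next to C10); the (Ra,R,R)-phosphoramidite is assumed to give (S)-8 in step 4, and if the sense is opposite its commercial antipode is used.

Step 1
Reactants: 1 3-methylcyclohex-2-en-1-one
Product: 2 2-iodo-3-methylcyclohex-2-en-1-one
Conditions: I2, pyridine, CH2Cl2, 0 °C to rt
Reagents that add atoms: iodine, II
Why: α-Iodination of the enone by the pyridine-mediated addition–iodination–elimination sequence (Baylis–Hillman-type α-halogenation) should give the vinyl iodide needed for cross-coupling, with no stereocentre involved.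

Step 2
Reactants: 2 2-iodo-3-methylcyclohex-2-en-1-one; 3 allyltributylstannane
Product: 4 2-allyl-3-methylcyclohex-2-en-1-one
Conditions: Pd(PPh3)4 (5 mol%), CuI (10 mol%), DMF, 50 °C
Reagents that add atoms: none
Why: A copper-assisted Stille coupling joins the vinyl iodide to the allyl group under neutral conditions, so the enone and the skipped diene of the product should not isomerise.

Step 3
Reactants: 4 2-allyl-3-methylcyclohex-2-en-1-one; 5 allyl methyl carbonate (excess)
Product: 6 methyl (2E)-4-(2-methyl-6-oxocyclohex-1-en-1-yl)but-2-en-1-yl carbonate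
Conditions: second-generation Hoveyda–Grubbs catalyst (3 mol%), CH2Cl2, 40 °C
Reagents that add atoms: none
Why: Olefin cross-metathesis of the terminal allyl group with an excess of the carbonate partner should give mainly the (E)-allylic carbonate, the tetrasubstituted enone alkene being inert to the ruthenium carbene.

Step 4
Reactants: 6 methyl (2E)-4-(2-methyl-6-oxocyclohex-1-en-1-yl)but-2-en-1-yl carbonate; 7 dimethyl malonate
Product: 8 dimethyl 2-[(2S)-1-(2-methyl-6-oxocyclohex-1-en-1-yl)but-3-en-2-yl]malonate
Conditions: [Ir(cod)Cl]2 (2 mol%), (Ra,R,R)-O,O'-(1,1'-binaphthalene-2,2'-diyl) N,N-bis(1-phenylethyl)phosphoramidite (4 mol%), 1,5,7-triazabicyclo[4.4.0]dec-5-ene (8 mol%), THF, rt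
Reagents that add atoms: none
Why: Iridium-catalysed asymmetric allylic alkylation delivers the malonate to the substituted terminus of the allyl–iridium intermediate (branched product), the chiral phosphoramidite fixing the C7 stereocentre as (S) and the expelled methoxide serving as the base.

Step 5
Reactants: 8 dimethyl 2-[(2S)-1-(2-methyl-6-oxocyclohex-1-en-1-yl)but-3-en-2-yl]malonate
Product: 9 dimethyl 2-[(2S)-4-bromo-1-(2-methyl-6-oxocyclohex-1-en-1-yl)butan-2-yl]malonate
Conditions: HBr (g), dibenzoyl peroxide (cat.), PhMe/hexane, hν, 0 °C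
Reagents that add atoms: hydrogen bromide, Br
Why: Radical-chain anti-Markovnikov hydrobromination (Kharasch addition) puts bromine on the terminal C9 because the bromine atom adds there to give the secondary C8 radical, while the tetrasubstituted enone and the malonate do not sustain the chain.

Step 6
Reactants: 9 dimethyl 2-[(2S)-4-bromo-1-(2-methyl-6-oxocyclohex-1-en-1-yl)butan-2-yl]malonate
Product: 11 dimethyl 2-[(2R,4aR,8aR)-4a-methyl-8-oxodecahydronaphthalen-2-yl]malonate (trans-fused), via cis-fused 8a-epimer 10 (not isolated)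
Conditions: (Me3Si)3SiH, AIBN, PhMe (0.005 M), 90 °C, syringe pump; then NaOMe, MeOH, rt
Reagents that add atoms: none
Why: The silyl radical abstracts bromine from 9 and the primary C9 radical adds to the enone β-carbon C10, after which the C5 α-keto radical takes a hydrogen atom from the silane (intramolecular Giese-type radical conjugate addition). The closest known reactions are tin- or silane-mediated cyclisations of 2-(4-haloalkyl)cycloalk-2-enones to decalones. Ring B closes in the 6-endo-trig mode. C10 is controlled by C7: in the chair-like transition state the malonyl group sits equatorial, which forces the C10 methyl axial and cis to it; C5 is then set under thermodynamic control by methoxide, the trans-fused ketone being the stable epimer as in 5α-4-oxo steroids. The step needs 6-endo over 5-exo closure, secured by the polarity match of the nucleophilic alkyl radical with the β-carbon of the C4 ketone (5-exo would attack the fully substituted α-carbon C5 and give an unstabilised radical), and cyclisation over premature reduction, secured by the slow hydrogen donor at high dilution.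

Step 7
Reactants: 11 dimethyl 2-[(2R,4aR,8aR)-4a-methyl-8-oxodecahydronaphthalen-2-yl]malonate
Product: 13 dimethyl 2-[(2R,4aS,8aR)-4a-methyl-8-(trifluoromethanesulfonyloxy)-1,2,3,4,4a,5,6,8a-octahydronaphthalen-2-yl]malonate, via dipotassium bis-enolate 12 (not isolated)
Conditions: KN(SiMe3)2 (2.2 equiv), THF, −78 °C; then PhNTf2, −78 to 0 °C
Reagents that add atoms: N-phenylbis(trifluoromethanesulfonimide), O=S(=O)(N(c1ccccc1)S(=O)(=O)C(F)(F)F)C(F)(F)F
Why: Enol triflate formation under kinetic control: the first equivalent of base parks the malonate as its unreactive enolate, the second removes a proton from the unhindered C3 methylene rather than from the tertiary C5–H next to the quaternary centre, and O-sulfonylation of the ketone enolate fixes the alkene at C3=C4.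

Step 8
Reactants: 13 dimethyl 2-[(2R,4aS,8aR)-4a-methyl-8-(trifluoromethanesulfonyloxy)-1,2,3,4,4a,5,6,8a-octahydronaphthalen-2-yl]malonate; 14 (tributylstannyl)methanol
Product: 15 dimethyl 2-[(2R,4aS,8aR)-8-(hydroxymethyl)-4a-methyl-1,2,3,4,4a,5,6,8a-octahydronaphthalen-2-yl]malonate
Conditions: Pd(PPh3)4 (10 mol%), LiCl, 1,4-dioxane, 100 °C
Reagents that add atoms: none
Why: Stille coupling of the enol triflate with the hydroxymethyl stannane (chloride-assisted transmetalation) installs C15 directly at the alcohol oxidation level without moving the C3=C4 alkene or touching the C5 stereocentre.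

Step 9
Reactants: 15 dimethyl 2-[(2R,4aS,8aR)-8-(hydroxymethyl)-4a-methyl-1,2,3,4,4a,5,6,8a-octahydronaphthalen-2-yl]malonate
Product: 16 2-[(2R,4aS,8aR)-8-(hydroxymethyl)-4a-methyl-1,2,3,4,4a,5,6,8a-octahydronaphthalen-2-yl]-3-methoxy-3-oxopropanoic acid (mixture at the malonate carbon)
Conditions: KOH (1.05 equiv), MeOH/THF, 0 °C to rt; then aq. HCl
Reagents that add atoms: potassium hydroxide, [K+].[OH-]
Why: Mono-saponification of the malonate stops after one ester because the resulting carboxylate deactivates its neighbour, and the new C11 stereocentre is of no consequence as it is destroyed in the next step.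

Step 10
Reactants: 16 2-[(2R,4aS,8aR)-8-(hydroxymethyl)-4a-methyl-1,2,3,4,4a,5,6,8a-octahydronaphthalen-2-yl]-3-methoxy-3-oxopropanoic acid
Product: 18 methyl 2-[(2R,4aR,8aR)-8-(hydroxymethyl)-4a-methyl-1,2,3,4,4a,5,6,8a-octahydronaphthalen-2-yl]prop-2-enoate, via Mannich base 17 (not isolated)
Conditions: (CH2O)n, Et2NH, EtOAc, 80 °C
Reagents that add atoms: formaldehyde (from paraformaldehyde), C=O
Why: Mannich reaction of the malonic half-ester with formaldehyde and diethylamine followed by decarboxylative loss of the amine (decarboxylative Mannich methylenation) should unveil the 2-substituted methyl acrylate under conditions that leave the allylic alcohol alone.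

Step 11
Reactants: 18 methyl 2-[(2R,4aR,8aR)-8-(hydroxymethyl)-4a-methyl-1,2,3,4,4a,5,6,8a-octahydronaphthalen-2-yl]prop-2-enoate; 19 (E)-4-hydroxycinnamic acid (p-coumaric acid)
Product: 21 methyl 2-[(2R,4aR,8aR)-8-({[(2E)-3-(4-hydroxyphenyl)prop-2-enoyl]oxy}methyl)-4a-methyl-1,2,3,4,4a,5,6,8a-octahydronaphthalen-2-yl]prop-2-enoate (CNP0161949.1), via alkoxyphosphonium coumarate 20 (not isolated)
Conditions: PPh3, DIAD, THF, 0 °C to rt
Reagents that add atoms: none
Why: Mitsunobu esterification activates the primary allylic C15 alcohol as its oxyphosphonium ion, which is displaced (SN2) by the coumarate carboxylate, the only partner acidic enough to be deprotonated by the betaine, so the free phenol needs no protection and the (E)-alkene is untouched.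

Compound list
1 | 3-methylcyclohex-2-en-1-one | CC1=CC(=O)CCC1 | starting material
2 | 2-iodo-3-methylcyclohex-2-en-1-one | CC1=C(I)C(=O)CCC1 | intermediate
3 | allyltributylstannane | C=CC[Sn](CCCC)(CCCC)CCCC | starting material
4 | 2-allyl-3-methylcyclohex-2-en-1-one | C=CCC1=C(C)CCCC1=O | intermediate
5 | allyl methyl carbonate | C=CCOC(=O)OC | starting material
6 | methyl (2E)-4-(2-methyl-6-oxocyclohex-1-en-1-yl)but-2-en-1-yl carbonate | COC(=O)OC/C=C/CC1=C(C)CCCC1=O | intermediate
7 | dimethyl malonate | COC(=O)CC(=O)OC | starting material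
8 | dimethyl 2-[(2S)-1-(2-methyl-6-oxocyclohex-1-en-1-yl)but-3-en-2-yl]malonate | C=C[C@H](CC1=C(C)CCCC1=O)C(C(=O)OC)C(=O)OC | intermediate
9 | dimethyl 2-[(2S)-4-bromo-1-(2-methyl-6-oxocyclohex-1-en-1-yl)butan-2-yl]malonate | BrCC[C@H](CC1=C(C)CCCC1=O)C(C(=O)OC)C(=O)OC | intermediate
10 | dimethyl 2-[(2R,4aR,8aS)-4a-methyl-8-oxodecahydronaphthalen-2-yl]malonate (cis-fused 8a-epimer of 11) | COC(=O)C(C(=O)OC)[C@@H]1CC[C@@]2(C)CCCC(=O)[C@H]2C1 | intermediate
11 | dimethyl 2-[(2R,4aR,8aR)-4a-methyl-8-oxodecahydronaphthalen-2-yl]malonate (trans-fused) | COC(=O)C(C(=O)OC)[C@@H]1CC[C@@]2(C)CCCC(=O)[C@@H]2C1 | intermediate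
12 | dipotassium bis-enolate of 11 (malonate enolate plus C3=C4 ketone enolate) | [K+].[K+].COC(=O)[C-](C(=O)OC)[C@@H]1CC[C@@]2(C)CCC=C([O-])[C@@H]2C1 | intermediate
13 | dimethyl 2-[(2R,4aS,8aR)-4a-methyl-8-(trifluoromethanesulfonyloxy)-1,2,3,4,4a,5,6,8a-octahydronaphthalen-2-yl]malonate | COC(=O)C(C(=O)OC)[C@@H]1CC[C@@]2(C)CCC=C(OS(=O)(=O)C(F)(F)F)[C@@H]2C1 | intermediate
14 | (tributylstannyl)methanol | CCCC[Sn](CCCC)(CCCC)CO | starting material
15 | dimethyl 2-[(2R,4aS,8aR)-8-(hydroxymethyl)-4a-methyl-1,2,3,4,4a,5,6,8a-octahydronaphthalen-2-yl]malonate | COC(=O)C(C(=O)OC)[C@@H]1CC[C@@]2(C)CCC=C(CO)[C@@H]2C1 | intermediate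
16 | 2-[(2R,4aS,8aR)-8-(hydroxymethyl)-4a-methyl-1,2,3,4,4a,5,6,8a-octahydronaphthalen-2-yl]-3-methoxy-3-oxopropanoic acid | COC(=O)C(C(=O)O)[C@@H]1CC[C@@]2(C)CCC=C(CO)[C@@H]2C1 | intermediate
17 | 2-[(diethylamino)methyl]-2-[(2R,4aR,8aR)-8-(hydroxymethyl)-4a-methyl-1,2,3,4,4a,5,6,8a-octahydronaphthalen-2-yl]-3-methoxy-3-oxopropanoic acid (Mannich base) | CCN(CC)CC(C(=O)O)(C(=O)OC)[C@@H]1CC[C@@]2(C)CCC=C(CO)[C@@H]2C1 | intermediate
18 | methyl 2-[(2R,4aR,8aR)-8-(hydroxymethyl)-4a-methyl-1,2,3,4,4a,5,6,8a-octahydronaphthalen-2-yl]prop-2-enoate | C=C(C(=O)OC)[C@@H]1CC[C@@]2(C)CCC=C(CO)[C@@H]2C1 | intermediate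
19 | (E)-4-hydroxycinnamic acid (p-coumaric acid) | OC(=O)/C=C/c1ccc(O)cc1 | starting material
20 | triphenylphosphonium ether of the C15 alcohol of 18, (E)-4-hydroxycinnamate salt | C=C(C(=O)OC)[C@@H]1CC[C@@]2(C)CCC=C(CO[P+](c3ccccc3)(c3ccccc3)c3ccccc3)[C@@H]2C1.[O-]C(=O)/C=C/c1ccc(O)cc1 | intermediate
21 | methyl 2-[(2R,4aR,8aR)-8-({[(2E)-3-(4-hydroxyphenyl)prop-2-enoyl]oxy}methyl)-4a-methyl-1,2,3,4,4a,5,6,8a-octahydronaphthalen-2-yl]prop-2-enoate | C=C(C(=O)OC)[C@@H]1CC[C@@]2(C)CCC=C(COC(=O)/C=C/c3ccc(O)cc3)[C@@H]2C1 | target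

Total step count: 11. Longest linear sequence: 11 steps (from 1 to 21).

Steps most likely to fail

Step 6 (key step). The primary C9 radical may take a hydrogen atom before the slow 6-endo closure onto the fully substituted C10, or the closure may show poor facial selectivity. The fallback sets out from 9 and replaces the radical chain by a nickel-catalysed reductive conjugate addition (NiCl2(dme), neocuproine, Mn powder, Et3SiCl, DMF, rt). This runs through a silyloxyallyl–nickel intermediate with no hydrogen donor present and should give the triethylsilyl enol ether F1. Mild acid hydrolysis followed by the methoxide equilibration of step 6 returns to 11.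

Step 5. Ionic Markovnikov addition of HBr (giving the secondary bromide) or acid-induced migration of the terminal alkene may compete with the radical chain. The fallback sets out from 4, replaces steps 3 to 5 and so also removes the dependence on the selectivity of step 4. Cross-metathesis of 4 with crotonaldehyde (second-generation Hoveyda–Grubbs catalyst) should give the (E)-enal F2. Iminium-catalysed Michael addition of dimethyl malonate 7 (diphenylprolinol trimethylsilyl ether, the enantiomer that leads to the (S)-adduct) should give the aldehyde F3. Aldehyde-selective reduction (NaBH4, MeOH, −78 °C) gives the alcohol F4, and Appel bromination (CBr4, PPh3, CH2Cl2) returns to 9.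

Step 11. The free phenol may be O-alkylated or oligomerise under Mitsunobu activation, and the phosphine may add to the acrylate. The fallback sets out from 18 and uses a protecting group instead of chemoselectivity. Carbodiimide esterification (EDC·HCl, DMAP, CH2Cl2) with commercial (E)-4-acetoxycinnamic acid should give the aryl acetate F5. Selective cleavage of the phenolic acetate (NH4OAc, aqueous MeOH, rt) then returns to 21.

Further compounds
F1 | step 6 | dimethyl 2-[(2R,4aR)-4a-methyl-8-(triethylsilyloxy)-1,2,3,4,4a,5,6,7-octahydronaphthalen-2-yl]malonate | COC(=O)C(C(=O)OC)[C@@H]1CC[C@@]2(C)CCCC(O[Si](CC)(CC)CC)=C2C1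
F2 | step 5 | (2E)-4-(2-methyl-6-oxocyclohex-1-en-1-yl)but-2-enal | O=C/C=C/CC1=C(C)CCCC1=O
F3 | step 5 | dimethyl 2-[(2S)-1-(2-methyl-6-oxocyclohex-1-en-1-yl)-4-oxobutan-2-yl]malonate | O=CC[C@H](CC1=C(C)CCCC1=O)C(C(=O)OC)C(=O)OC
F4 | step 5 | dimethyl 2-[(2S)-4-hydroxy-1-(2-methyl-6-oxocyclohex-1-en-1-yl)butan-2-yl]malonate | OCC[C@H](CC1=C(C)CCCC1=O)C(C(=O)OC)C(=O)OC
F5 | step 11 | methyl 2-[(2R,4aR,8aR)-8-({[(2E)-3-(4-acetoxyphenyl)prop-2-enoyl]oxy}methyl)-4a-methyl-1,2,3,4,4a,5,6,8a-octahydronaphthalen-2-yl]prop-2-enoate | C=C(C(=O)OC)[C@@H]1CC[C@@]2(C)CCC=C(COC(=O)/C=C/c3ccc(OC(C)=O)cc3)[C@@H]2C1
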